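The ring sequence C(OAc)–CMe2–CH(chain)–C(Me)=CH–CH2 of the target is, atom for atom, the six-membered ring of chrysanthenone, whose C=O bridge ties the two stereocentres cis. The route therefore makes the CMe2–CH(chain) ring bond not by polyene cyclisation but by the photochemical 1,3-shift of the CMe2 bridge in commercial (1S,5S)-verbenone, a bicyclo[3.1.1]heptenone. This one isomerisation closes the target carbocycle, relays the pool stereocentre to the chain-bearing carbon and places the trisubstituted alkene, which Bredt's rule then locks. Baeyer–Villiger excision of the bridge turns C–C into C–O with retention. The bridge carbon becomes C1′ of the chain, which is completed by B-alkyl Suzuki coupling with a C19 alkenyl iodide.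

Key step: step 1

Remark on the structure: the SMILES is read as (1S,5R), with OAc and side chain cis on the ring and the three stereodefined chain alkenes E. Target ring locants are C1 (CHOAc), C2 (CH2), C3 (=CH), C4 (=CMe), C5 (CH–chain) and C6 (CMe2); the chain is C1′, C2′ and so on.
Assumption: commercial (1S,5S)-(−)-verbenone is taken as enantiopure.

Step 1
Reactants: 1 (1S,5S)-(−)-verbenone
Product: 2 (1R,5S)-chrysanthenone
Conditions: hν (365 nm LED, or Hg lamp behind a λ > 340 nm filter), cyclohexane (dilute), N2, 10–15 °C, stopped short of full conversion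
Reagents that add atoms: none
Why: n→π* excitation of the enone breaks the strained, allylic C5–C6 bond (γ-carbon to CMe2) to a tertiary-alkyl/oxapentadienyl biradical that recloses at the enone α-carbon C3, a photochemical [1,3]-sigmatropic alkyl shift that is the known behaviour of this enone class. The radical recombination closes the four-membered C1–C2–C3–C6 ketone ring and, with the same bond, the six-membered ring C1–C6–C3–C4–C5–C7 that is the carbocycle of the target (new bond = target C6–C5). C1 of 1 (target C1) is an untouched pool stereocentre, and the new stereocentre C3 of 1 (target C5) is controlled by the tether, because C6 stays bound to C1, can reach C3 only on the face it leaves, and only the cis-bridged bicyclo[3.1.1] frame can exist. The double bond arrives at C4=C5 of 1 (target C4=C3) and cannot drift towards the bridgehead (Bredt's rule), which settles the endocyclic trisubstituted regiochemistry. The selectivity needed is survival of 2, whose Norrish type I cleavage leads to an achiral dienylketene and thus to loss of ee; light that the conjugated enone 1 absorbs but the β,γ-enone 2 hardly does, an inert solvent, low temperature and incomplete conversion secure it.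

Step 2
Reactants: 2 (1R,5S)-chrysanthenone
Product: 4 2,3-epoxy-2,8,8-trimethyl-6-oxabicyclo[3.2.1]octan-7-one (oxirane anti to CMe2), via chrysanthenone 2,3-epoxide 3 (not isolated)
Conditions: mCPBA (2.5 equiv), NaHCO3 (buffer), CH2Cl2, 0 °C to rt
Reagents that add atoms: mCPBA, OOC(=O)c1cccc(Cl)c1
Why: Prilezhaev epoxidation of the trisubstituted alkene (peracid approaches anti to the CMe2 bridge, which sets the two transient oxirane centres) outruns ketone oxidation and removes the allylic assistance at bridgehead C1, so that in the ensuing Baeyer–Villiger oxidation of the strained cyclobutanone the bridgehead C5, rather than the one β to the C–O dipole, should migrate with retention, which sets the C–O stereocentre cis to the carbonyl carbon.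

Step 3
Reactants: 4 epoxy lactone
Product: 5 (1R,5S)-2,8,8-trimethyl-6-oxabicyclo[3.2.1]oct-2-en-7-one
Conditions: Re2O7 (cat.), P(OPh)3, toluene, 100 °C
Reagents that add atoms: none
Why: Rhenium-catalysed oxygen-atom transfer from epoxide to phosphite (stereospecific epoxide deoxygenation) restores the ring alkene and erases both oxirane centres, while the lactone is inert and the bridgehead position of C1 forbids both epimerisation and conjugation.

Step 4
Reactants: 5 unsaturated γ-lactone
Product: 7 (1R,5S)-2,8,8-trimethyl-6-oxabicyclo[3.2.1]oct-2-en-7-ol (lactol, anomers), via aluminium lactolate 6 (not isolated)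
Conditions: DIBAL-H (1.1 equiv), CH2Cl2, −78 °C; aq. Rochelle salt
Reagents that add atoms: none
Why: Partial lactone reduction with DIBAL-H stops at the tetrahedral aluminium lactolate at low temperature, and the new anomeric centre is of no consequence because it is lost in step 5.

Step 5
Reactants: 7 lactol
Product: 9 (1S,5R)-5-ethenyl-4,6,6-trimethylcyclohex-3-en-1-ol, via open hydroxy aldehyde 8 (not isolated)
Conditions: Ph3PCH3Br, KHMDS (3 equiv each), THF, −78 to 0 °C, lactol added to the preformed ylide
Reagents that add atoms: methyltriphenylphosphonium bromide, C[P+](c1ccccc1)(c1ccccc1)c1ccccc1.[Br-]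
Why: Wittig methylenation of the ring-opened lactol, in which fast addition of the unstabilised ylide at low temperature should outrun deprotonation at the allylic α-carbon C5, so that no stereocentre is made or touched.

Step 6
Reactants: 9 vinyl alcohol
Product: 10 (1S,5R)-5-ethenyl-4,6,6-trimethylcyclohex-3-en-1-yl acetate
Conditions: Ac2O, Et3N, DMAP (cat.), CH2Cl2, rt
Reagents that add atoms: acetic anhydride, CC(=O)OC(C)=O
Why: DMAP-catalysed acyl transfer acetylates the equatorial alcohol next to CMe2, as it does 3β-hydroxy-4,4-dimethyl triterpenoids, and the C–O bond is not broken, so the configuration is kept.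

Step 7
Reactants: 11 (2E,6E)-farnesyl bromide; 12 propyne
Product: 15 (6E,10E)-2,6,10-trimethylhexadeca-2,6,10-trien-14-yne, via 1,3-dilithiopropyne 13 (not isolated), via lithium acetylide 14 (not isolated)
Conditions: 12, n-BuLi (2 equiv per propyne), TMEDA, Et2O–hexane, −78 to 0 °C; 11, −78 to 0 °C; then MeI, DMPU, 0 °C to rt
Reagents that add atoms: iodomethane, CI
Why: SN2 alkylation of the primary allylic bromide at the more reactive propargylic carbon of the dianion builds the tail-to-tail CH2–CH2 link, and methylation of the remaining acetylide caps the alkyne without touching the E-alkenes.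

Step 8
Reactants: 15 methyl alkyne
Product: 17 (6E,10E,14E)-15-iodo-2,6,10-trimethylhexadeca-2,6,10,14-tetraene, via alkenylzirconocene chloride 16 (not isolated)
Conditions: Cp2Zr(H)Cl (excess), THF, 45 °C; then I2, 0 °C
Reagents that add atoms: iodine, II
Why: Hydrozirconation with Schwartz reagent adds H and Zr syn, excess reagent with warming equilibrates Zr to the less hindered methyl-bearing carbon, and iodinolysis with retention gives the E-iodide, while the trisubstituted alkenes do not react.

Step 9
Reactants: 10 vinyl acetate; 17 alkenyl iodide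
Product: 19 (1S,5R)-4,6,6-trimethyl-5-[(3E,7E,11E)-3,8,12,16-tetramethylheptadeca-3,7,11,15-tetraen-1-yl]cyclohex-3-en-1-yl acetate, via B-alkyl-9-BBN 18 (not isolated)
Conditions: 9-BBN, THF, 0 °C to rt; then 17, Pd(dppf)Cl2 (cat.), AsPh3 (cat.), aq. K3PO4, DMF, rt
Reagents that add atoms: none
Why: 9-BBN hydroborates only the monosubstituted alkene in the anti-Markovnikov sense, and the B-alkyl Suzuki–Miyaura coupling joins C2′ to C3′ with retention of the iodide geometry, leaving the acetate, ring alkene and both stereocentres untouched.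

Compound list
1 | (1S,5S)-4,6,6-trimethylbicyclo[3.1.1]hept-3-en-2-one, (−)-verbenone | CC1=CC(=O)[C@H]2C[C@@H]1C2(C)C | starting material
2 | (1R,5S)-2,7,7-trimethylbicyclo[3.1.1]hept-2-en-6-one, chrysanthenone | CC1=CC[C@@H]2C(=O)[C@H]1C2(C)C | intermediate
3 | chrysanthenone 2,3-epoxide, oxirane on the C=O-bridge face | C[C@@]12O[C@@H]1C[C@@H]3C(=O)[C@H]2C3(C)C | intermediate
4 | 2,3-epoxy-2,8,8-trimethyl-6-oxabicyclo[3.2.1]octan-7-one | C[C@@]12O[C@@H]1C[C@@H]3OC(=O)[C@H]2C3(C)C | intermediate
5 | (1R,5S)-2,8,8-trimethyl-6-oxabicyclo[3.2.1]oct-2-en-7-one | CC1=CC[C@@H]2OC(=O)[C@H]1C2(C)C | intermediate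
6 | diisobutylaluminium lactolate of 5 | CC1=CC[C@@H]2OC(O[Al](CC(C)C)CC(C)C)[C@H]1C2(C)C | intermediate
7 | (1R,5S)-2,8,8-trimethyl-6-oxabicyclo[3.2.1]oct-2-en-7-ol (anomers) | CC1=CC[C@@H]2OC(O)[C@H]1C2(C)C | intermediate
8 | (1R,5S)-5-hydroxy-2,6,6-trimethylcyclohex-2-ene-1-carbaldehyde | O[C@H]1CC=C(C)[C@@H](C=O)C1(C)C | intermediate
9 | (1S,5R)-5-ethenyl-4,6,6-trimethylcyclohex-3-en-1-ol | O[C@H]1CC=C(C)[C@@H](C=C)C1(C)C | intermediate
10 | (1S,5R)-5-ethenyl-4,6,6-trimethylcyclohex-3-en-1-yl acetate | CC(=O)O[C@H]1CC=C(C)[C@@H](C=C)C1(C)C | intermediate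
11 | (2E,6E)-farnesyl bromide | BrC/C=C(\C)CC/C=C(\C)CCC=C(C)C | starting material
12 | propyne | CC#C | starting material
13 | 1,3-dilithiopropyne | [Li]CC#C[Li] | intermediate
14 | lithium (5E,9E)-6,10,14-trimethylpentadeca-5,9,13-trien-1-yn-1-ide | [Li]C#CCC/C=C(\C)CC/C=C(\C)CCC=C(C)C | intermediate
15 | (6E,10E)-2,6,10-trimethylhexadeca-2,6,10-trien-14-yne | CC#CCC/C=C(\C)CC/C=C(\C)CCC=C(C)C | intermediate
16 | (E)-alkenylzirconocene chloride, Zr on the methyl-bearing carbon (Cp rings drawn σ-bound) | Cl[Zr](C1C=CC=C1)(C1C=CC=C1)/C(C)=C/CC/C=C(\C)CC/C=C(\C)CCC=C(C)C | intermediate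
17 | (6E,10E,14E)-15-iodo-2,6,10-trimethylhexadeca-2,6,10,14-tetraene | I/C(C)=C/CC/C=C(\C)CC/C=C(\C)CCC=C(C)C | intermediate
18 | B-[2-((1R,5S)-5-acetoxy-2,6,6-trimethylcyclohex-2-en-1-yl)ethyl]-9-BBN | CC(=O)O[C@H]1CC=C(C)[C@@H](CCB2C3CCCC2CCC3)C1(C)C | intermediate
19 | CNP0313409.1, (1S,5R)-4,6,6-trimethyl-5-[(3E,7E,11E)-3,8,12,16-tetramethylheptadeca-3,7,11,15-tetraen-1-yl]cyclohex-3-en-1-yl acetate | CC(=O)O[C@H]1CC=C(C)[C@@H](CC/C(C)=C/CC/C=C(\C)CC/C=C(\C)CCC=C(C)C)C1(C)C | target

Total steps: 9. Longest linear sequence: 7 (steps 1–6 and 9).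

Steps most likely to fail

1. Step 2. The wrong bridgehead may migrate in the Criegee adduct, or the oxirane next to the strained ring may rearrange under acid. The fallback sets out from 2 and uses the better-migrating allylic bridgehead instead of fighting it.
   - Ethereal diazomethane (Et2O–MeOH, 0 °C) expands the cyclobutanone by one carbon with migration of the allylic carbon to (1R,5S)-2,8,8-trimethylbicyclo[3.2.1]oct-2-en-6-one F1.
   - Baeyer–Villiger oxidation with bis(trimethylsilyl) peroxide/TMSOTf (spares alkenes; secondary bridgehead over CH2) gives the δ-lactone (1S,5R)-6,9,9-trimethyl-2-oxabicyclo[3.3.1]non-6-en-3-one F2.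
   - LiAlH4 gives the diol (1S,5R)-5-(2-hydroxyethyl)-4,6,6-trimethylcyclohex-3-en-1-ol F3.
   - I2/PPh3/imidazole converts only the primary alcohol, to the iodo alcohol F4, and Ac2O/DMAP gives the iodo acetate F5.
   - Zn/LiCl gives the alkylzinc iodide F6, and a Pd-catalysed Negishi coupling with 17 comes back to the route at 19.

2. Step 1. Secondary photolysis of the product, by reversible α-cleavage through the achiral ketene, may erode the enantiopurity. The fallback sets out from 5, made from the scalemic material, and replaces reliance on chirality transfer by a classical resolution.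
   - LiOH (THF–H2O) opens the lactone to (1R,5S)-5-hydroxy-2,6,6-trimethylcyclohex-2-ene-1-carboxylic acid F7.
   - F7 is crystallised as its 1-phenylethylammonium salt F8, using enantiopure amine of the handedness that deposits the (1R,5S)-acid.
   - Acidification and carbodiimide lactonisation come back at 5.

3. Step 5. Deprotonation at the doubly activated C5–H of the open aldehyde may cause epimerisation or a shift of the alkene into conjugation. The fallback sets out from 7 and never exposes the aldehyde to base.
   - The non-basic organocerium from TMSCH2MgCl/CeCl3 adds to the aldehyde to give the β-hydroxysilane (1S,5R)-5-[1-hydroxy-2-(trimethylsilyl)ethyl]-4,6,6-trimethylcyclohex-3-en-1-ol F9.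
   - An acid-induced Peterson elimination (BF3·OEt2, CH2Cl2, 0 °C) comes back at 9.

Further compounds
F1 | step 2 | (1R,5S)-2,8,8-trimethylbicyclo[3.2.1]oct-2-en-6-one | CC1=CC[C@@H]2C(=O)C[C@H]1C2(C)C
F2 | step 2 | (1S,5R)-6,9,9-trimethyl-2-oxabicyclo[3.3.1]non-6-en-3-one | CC1=CC[C@@H]2OC(=O)C[C@H]1C2(C)C
F3 | step 2 | (1S,5R)-5-(2-hydroxyethyl)-4,6,6-trimethylcyclohex-3-en-1-ol | O[C@H]1CC=C(C)[C@@H](CCO)C1(C)C
F4 | step 2 | (1S,5R)-5-(2-iodoethyl)-4,6,6-trimethylcyclohex-3-en-1-ol | O[C@H]1CC=C(C)[C@@H](CCI)C1(C)C
F5 | step 2 | (1S,5R)-5-(2-iodoethyl)-4,6,6-trimethylcyclohex-3-en-1-yl acetate | CC(=O)O[C@H]1CC=C(C)[C@@H](CCI)C1(C)C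
F6 | step 2 | 2-[(1R,5S)-5-acetoxy-2,6,6-trimethylcyclohex-2-en-1-yl]ethylzinc iodide | CC(=O)O[C@H]1CC=C(C)[C@@H](CC[Zn]I)C1(C)C
F7 | step 1 | (1R,5S)-5-hydroxy-2,6,6-trimethylcyclohex-2-ene-1-carboxylic acid | O[C@H]1CC=C(C)[C@@H](C(=O)O)C1(C)C
F8 | step 1 | 1-phenylethylammonium salt of F7 (the structure does not show the hand of the amine) | O[C@H]1CC=C(C)[C@@H](C(=O)[O-])C1(C)C.CC([NH3+])c1ccccc1
F9 | step 5 | (1S,5R)-5-[1-hydroxy-2-(trimethylsilyl)ethyl]-4,6,6-trimethylcyclohex-3-en-1-ol (carbinol epimers) | O[C@H]1CC=C(C)[C@@H](C(O)C[Si](C)(C)C)C1(C)C
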